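All runs stem from a simulated flask from invented constants; noise was put on by code.

One mM of E taken by D is one mM that G cannot meet, so I reckoned with free E, the charge c(E) less the charge c(D). No earlier run changes c(D), so this subtraction is a guess.

| flask | Q | E | D | remark | time |
|---|---|---|---|---|---|
| epsilon | 20 mM | 51 mM (in portions, 3) | 1 mM | run made earlier; portions every 12 h |  |
| gamma | 20 mM | 120 mM (in portions, 3) | 1 mM | run made earlier; portions every 12 h |  |
| delta | 54 mM | 36 mM (in portions, 3) | 1 mM | run made earlier; portions every 12 h |  |
| north | 20 mM | 36.0 mM (in portions, 3) | 1.00 mM | the portions of E follow each other after 4.0 h, the first at the start | 3.0 d |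
| south-west | 20 mM | 36.0 mM (in portions, 3) | 1.00 mM | the portions of E follow each other after 12 h, the first at the start | 3.0 d |
| north-east | 20 mM | 36.0 mM (in portions, 3) | 1.00 mM | the portions of E follow each other after 8.0 h, the first at the start | 3.0 d |
| south | 80 mM | 36.0 mM (in portions, 3) | 1.00 mM | the portions of E follow each other after 12 h, the first at the start | 3.0 d |
| south-east | 80 mM | 36.0 mM (in portions, 3) | 1.50 mM | the portions of E follow each other after 4.0 h, the first at the start | 3.0 d |
| west | 20 mM | 80.0 mM (in portions, 3) | 3.00 mM | the portions of E follow each other after 12 h, the first at the start | 3.0 d |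

| run | time / d | X / % |
|---|---|---|
| epsilon | 0.417 | 4.9 |
| epsilon | 0.833 | 10.6 |
| epsilon | 1.25 | 20.0 |
| epsilon | 1.67 | 27.3 |
| epsilon | 2.00 | 30.8 |
| epsilon | 2.50 | 36.4 |
| epsilon | 3.00 | 41.8 |
| gamma | 0.250 | 4.8 |
| gamma | 0.333 | 8.7 |
| gamma | 0.500 | 10.8 |
| gamma | 0.833 | 24.7 |
| gamma | 1.25 | 39.4 |
| gamma | 2.08 | 58.8 |
| gamma | 3.00 | 68.1 |
| delta | 0.250 | 2.1 |
| delta | 0.417 | 2.8 |
| delta | 0.833 | 5.6 |
| delta | 1.67 | 13.6 |
| delta | 3.00 | 19.7 |

(standard deviation of a reading: 0.5 percentage points)

- percent here means Q units held: one J counts as two
- steps thought possible: Q -> G; E + G -> X; 2 G -> J; E + D -> Z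
- no earlier run changes the charge of D; that part of a forecast is a guess

- the flasks by amount of X, in percent of the Q charged, highest first, at 3.0 d (north / south-west / north-east / south / south-east / west)
- the amount of X, in percent of the Q charged of the flask you put first, at 3.0 d
- the amount of X, in percent of the Q charged of the flask you put last, at 3.0 d

G has two ways out: with E to X, at a rate that goes with c(G), and in pairs to J, at a rate that goes with c(G) squared. Let y be the share of the Q charged standing as X, and count the rest as lost to pairing, which is rough, since part of it may still stand as G. Steady c(G) is a further rough assumption of mine; with it, setting these two rates against each other leaves one product: the lost share divided by y squared, times free E squared over c(Q). I took this product as a working number for a forecast, not as a constant of the flask. The last readings, at 3.00 d with portions 12 h apart, give 416 mM for epsilon, 487 mM for gamma and 469 mM for delta. Their mean, 458 mM, is my split number, a kind of selectivity factor.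

Solved for y, it gave west 54.4%, south-west 30.5% and south 16.7%, so west stood first of these and south last. The number was read at 12 h spacing, so it does not reach the closer portions. I simply placed north and north-east above south-west, and south-east above south, with the earliest E highest.

The forecast said west > north > north-east > south-west > south-east > south, with 53% and 16%, and held that “Earlier dosing helps, and high Q hurts.” The flasks gave west > north > north-east > south-west > south-east > south, with 54.5% and 15.5%.

    Q → G (k = 1.80 × 10⁻⁴ /s)
    E + G → X (k = 9.10 × 10⁻⁵ /M/s)
    2 G → J (k = 1.10 × 10⁻⁴ /M/s)
    E + D → Z (k = 0.00280 /M/s)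

Against my figures, west gave 54.5%, south-west 31.4% and south 15.5%, which is 1.2 percentage points below my figure. A flask like south but with 0.60 mM of D has free E of 35.4 mM instead of 35.0 mM. The split number then gives 16.9%, a move of 0.20 points from south. That flask gave 15.7% of X, and at 3.00 d it held 0.600 mM of Z.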